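**Plan**
- Retrosynthesis: first the three aryl MOM acetals and the C2' silyl ether are cut, then the ring A–C(=O) bond to the benzoyl group, then C2'–O is traced back to C2'–B. The last cut removes the ring A–C1' and C2'–C3' bonds together.
- Enabling feature: the triad ring A (the phloroglucinol ring)–C1'H2–C2'H(O)–C3'(=CH2). The carbinol carbon C2' sits between a benzylic methylene and a 1,1-disubstituted alkene carbon, so C1'–C2' can be a vinyl unit inserted between an aryl electrophile and an alkenylboron migrating group.
- Forward: phloroglucinol is taken to aryl triflate 6 (3 steps), sulcatone to dienyl boronate 11 (2 steps), tetravinylstannane to vinyllithium 13 (1 step). The three are joined in step 7; no ring is formed anywhere (ring A and the phenyl ring B are bought).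
- After the coupling: C–B to C–O with retention, silylation, ortho-lithiation between two MOM ethers with benzoylation, and global deprotection.
- Stereochemistry: the only stereocentre (C2', R) is set by the chiral bisphosphine on palladium in step 7, transferred by stereoretentive oxidation in step 8, and not touched afterwards.

Key step: step 7

Assumption: L is the (Sp,Sp)-MandyPhos ligand 1,1'-bis[bis(4-methoxy-3,5-dimethylphenyl)phosphino]-2,2'-bis[(R)-α-(dimethylamino)benzyl]ferrocene; this antipode is taken to give the (R)-boronate by analogy with the facial preference known for aryl and alkenyl migrating groups, and its mirror image would be used, with nothing else changed, if a first run showed the opposite sense.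

**Route**

Step 1
Reactants: 1 phloroglucinol
Product: 2 1,3,5-tris(methoxymethoxy)benzene
Conditions: MOMCl, iPr2NEt, DMF, 0 °C → rt
Reagents that add atoms: chloromethyl methyl ether, COCCl
Why: O-alkylation of the three phenols with the reactive α-chloro ether under amine base (Williamson-type acetal formation) should give the tris-acetal, whose oxygen substituents later direct both lithiations.

Step 2
Reactants: 2 1,3,5-tris(methoxymethoxy)benzene
Product: 5 2,4,6-tris(methoxymethoxy)phenol, via 2,4,6-tris(methoxymethoxy)phenyllithium 3 (not isolated), via lithium aryltrimethoxyborate 4 (not isolated)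
Conditions: n-BuLi, THF, 0 °C → rt; B(OMe)3, −78 °C → rt; AcOH, 30% H2O2, 0 °C → rt
Reagents that add atoms: hydrogen peroxide, OO
Why: Directed ortho-metalation at a carbon flanked by two chelating MOM ethers, borylation, and oxidative 1,2-aryl shift from boron to oxygen (boronate oxidation) should install the hydroxyl at the only type of ring position available, with the mildly acidic oxidation sparing the acetals.

Step 3
Reactants: 5 2,4,6-tris(methoxymethoxy)phenol
Product: 6 2,4,6-tris(methoxymethoxy)phenyl trifluoromethanesulfonate
Conditions: Tf2O, pyridine, CH2Cl2, −20 → 0 °C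
Reagents that add atoms: trifluoromethanesulfonic anhydride, O=S(=O)(OS(=O)(=O)C(F)(F)F)C(F)(F)F
Why: O-sulfonylation (triflation) of the phenol is fast at low temperature even between two ortho substituents, and excess pyridine keeps the medium basic so the acetals survive.

Step 4
Reactants: 7 6-methylhept-5-en-2-one (sulcatone)
Product: 9 6-methylhepta-1,5-dien-2-yl trifluoromethanesulfonate, via lithium 6-methylhepta-1,5-dien-2-olate 8 (not isolated)
Conditions: LiN(iPr)2, THF, −78 °C (ketone added to base); N-(5-chloropyridin-2-yl)triflimide, −78 → −20 °C; H2O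
Reagents that add atoms: N-(5-chloropyridin-2-yl)bis(trifluoromethanesulfonyl)imide, O=S(=O)(N(c1ccc(Cl)cn1)S(=O)(=O)C(F)(F)F)C(F)(F)F
Why: Kinetic deprotonation of the methyl ketone by the hindered amide base at the methyl group, followed by O-triflation of the enolate with a triflimide that reacts at low temperature, should give the terminal enol triflate before the enolate can equilibrate.

Step 5
Reactants: 9 6-methylhepta-1,5-dien-2-yl trifluoromethanesulfonate; 10 bis(pinacolato)diboron
Product: 11 4,4,5,5-tetramethyl-2-(6-methylhepta-1,5-dien-2-yl)-1,3,2-dioxaborolane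
Conditions: PdCl2(PPh3)2 (3 mol %), PPh3 (6 mol %), KOPh, toluene, 50 °C
Reagents that add atoms: none
Why: Miyaura borylation of a 1-alkenyl triflate (oxidative addition to zerovalent palladium, transmetallation with the phenoxide-activated diboron, reductive elimination) should give the alkenyl boronate, with the weak base preventing Suzuki homocoupling.

Step 6
Reactants: 12 tetravinylstannane
Product: 13 vinyllithium
Conditions: n-BuLi, pentane, rt; solid filtered, washed with pentane, dissolved in THF and titrated
Reagents that add atoms: n-butyllithium, [Li]CCCC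
Why: Tin–lithium exchange is driven by precipitation of vinyllithium from pentane and should give a halide-free reagent, which matters because halide would bind the cationic palladium of step 7.

Step 7
Reactants: 11 4,4,5,5-tetramethyl-2-(6-methylhepta-1,5-dien-2-yl)-1,3,2-dioxaborolane; 13 vinyllithium; 6 2,4,6-tris(methoxymethoxy)phenyl trifluoromethanesulfonate
Product: 15 2-[(2R)-7-methyl-3-methylidene-1-[2,4,6-tris(methoxymethoxy)phenyl]oct-6-en-2-yl]-4,4,5,5-tetramethyl-1,3,2-dioxaborolane, via lithium dienyl(vinyl)borate complex 14 (not isolated)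
Conditions: 13, THF, 0 °C → rt; then 6, Pd(OAc)2 (3 mol %), L (3.6 mol %), THF, 60 °C; short silica pad, used directly
Reagents that add atoms: none
Why: Vinyllithium adds to boron of 11 to give the bis(alkenyl) ate complex 14; the cationic arylpalladium species formed by oxidative addition of triflate 6 to zerovalent palladium (generated from Pd(OAc)2 and L) binds the unsubstituted vinyl group, which triggers 1,2-migration of the dienyl group from boron to the boron-bearing carbon anti to palladium, and reductive elimination then forms the ring A–C1' bond. The closest known reaction type is the palladium-catalysed enantioselective conjunctive cross-coupling of bis(alkenyl)boron ate complexes with aryl triflates, which gives α-chiral allylic boronates. No ring is closed; two skeletal bonds (ring A–C1' and C2'–C3') and the C2' stereocentre arise in one operation. The configuration at C2' is controlled by the chiral bisphosphine on palladium, which selects the enantiotopic face of the complexed vinyl group, and the metallate shift that follows is stereospecific. The step needs activation of the vinyl group and not of the dienyl group, and this is secured by the 1,1-disubstitution of the dienyl alkene, which makes it the poorer π-ligand for the crowded palladium centre and therefore the migrating group; the weakly coordinating triflate and halide-free 13 keep palladium cationic so that the metallate shift outruns direct transmetallation.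

Step 8
Reactants: 15 the (R)-allylic pinacol boronate
Product: 16 (2R)-7-methyl-3-methylidene-1-[2,4,6-tris(methoxymethoxy)phenyl]oct-6-en-2-ol
Conditions: 3 M NaOH aq, 30% H2O2, THF, 0 °C → rt
Reagents that add atoms: hydrogen peroxide, OO
Why: Boronate oxidation proceeds by hydroperoxide addition to boron and 1,2-shift of carbon to oxygen with retention and without allylic transposition, so the C–B configuration should be carried unchanged into the (R)-alcohol, while the acetals and both alkenes are inert to basic peroxide.

Step 9
Reactants: 16 (2R)-7-methyl-3-methylidene-1-[2,4,6-tris(methoxymethoxy)phenyl]oct-6-en-2-ol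
Product: 17 tert-butyl(dimethyl){[(2R)-7-methyl-3-methylidene-1-[2,4,6-tris(methoxymethoxy)phenyl]oct-6-en-2-yl]oxy}silane
Conditions: TBSCl, imidazole, DMF, rt
Reagents that add atoms: tert-butyldimethylsilyl chloride, CC(C)(C)[Si](C)(C)Cl
Why: Imidazole-promoted silylation of the secondary alcohol masks the only acidic proton, so that the next step needs a single equivalent of base and no alkoxide sits next to the ring.

Step 10
Reactants: 17 the silyl ether; 18 N-methoxy-N-methylbenzamide
Product: 20 {3-[(2R)-2-(tert-butyldimethylsilyloxy)-7-methyl-3-methylideneoct-6-en-1-yl]-2,4,6-tris(methoxymethoxy)phenyl}(phenyl)methanone, via ring-lithiated silyl ether 19 (not isolated)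
Conditions: n-BuLi, THF, 0 °C; then 18, −78 → 0 °C; H2O
Reagents that add atoms: none
Why: Directed ortho-metalation at the ring carbon between two MOM ethers (the two such positions are equivalent) followed by Weinreb ketone synthesis should give the diaryl ketone, the chelated tetrahedral adduct preventing a second addition.

Step 11
Reactants: 20 the protected benzophenone
Product: 21 [2,4,6-trihydroxy-3-[(2R)-2-hydroxy-7-methyl-3-methylideneoct-6-en-1-yl]phenyl](phenyl)methanone
Conditions: HCl (1 M in MeOH), 0 °C → rt
Reagents that add atoms: none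
Why: Acid-catalysed acetal exchange with methanol removes the three aryl MOM groups (made better leaving groups by the ortho or para acyl group) and methanolysis cleaves the secondary silyl ether, while dilute acid at room temperature should not protonate the isolated alkenes or ionise the allylic alcohol, as the routine survival of prenyl groups under such conditions suggests.

**Compound list**

1 | phloroglucinol | Oc1cc(O)cc(O)c1 | starting material
2 | 1,3,5-tris(methoxymethoxy)benzene | COCOc1cc(OCOC)cc(OCOC)c1 | intermediate
3 | 2,4,6-tris(methoxymethoxy)phenyllithium | [Li]c1c(OCOC)cc(OCOC)cc1OCOC | intermediate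
4 | lithium trimethoxy[2,4,6-tris(methoxymethoxy)phenyl]borate | [Li+].CO[B-](OC)(OC)c1c(OCOC)cc(OCOC)cc1OCOC | intermediate
5 | 2,4,6-tris(methoxymethoxy)phenol | COCOc1cc(OCOC)c(O)c(OCOC)c1 | intermediate
6 | 2,4,6-tris(methoxymethoxy)phenyl trifluoromethanesulfonate | COCOc1cc(OCOC)c(OS(=O)(=O)C(F)(F)F)c(OCOC)c1 | intermediate
7 | 6-methylhept-5-en-2-one (sulcatone) | CC(=O)CCC=C(C)C | starting material
8 | lithium 6-methylhepta-1,5-dien-2-olate | [Li]OC(=C)CCC=C(C)C | intermediate
9 | 6-methylhepta-1,5-dien-2-yl trifluoromethanesulfonate | C=C(CCC=C(C)C)OS(=O)(=O)C(F)(F)F | intermediate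
10 | bis(pinacolato)diboron | CC1(C)OB(OC1(C)C)B1OC(C)(C)C(C)(C)O1 | starting material
11 | 4,4,5,5-tetramethyl-2-(6-methylhepta-1,5-dien-2-yl)-1,3,2-dioxaborolane | C=C(CCC=C(C)C)B1OC(C)(C)C(C)(C)O1 | intermediate
12 | tetravinylstannane | C=C[Sn](C=C)(C=C)C=C | starting material
13 | vinyllithium | [Li]C=C | intermediate
14 | lithium (6-methylhepta-1,5-dien-2-yl)(vinyl)(pinacolato)borate | [Li+].C=C[B-]1(C(=C)CCC=C(C)C)OC(C)(C)C(C)(C)O1 | intermediate
15 | 2-[(2R)-7-methyl-3-methylidene-1-[2,4,6-tris(methoxymethoxy)phenyl]oct-6-en-2-yl]-4,4,5,5-tetramethyl-1,3,2-dioxaborolane | C=C(CCC=C(C)C)[C@H](B1OC(C)(C)C(C)(C)O1)Cc1c(OCOC)cc(OCOC)cc1OCOC | intermediate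
16 | (2R)-7-methyl-3-methylidene-1-[2,4,6-tris(methoxymethoxy)phenyl]oct-6-en-2-ol | C=C(CCC=C(C)C)[C@H](O)Cc1c(OCOC)cc(OCOC)cc1OCOC | intermediate
17 | tert-butyl(dimethyl){[(2R)-7-methyl-3-methylidene-1-[2,4,6-tris(methoxymethoxy)phenyl]oct-6-en-2-yl]oxy}silane | C=C(CCC=C(C)C)[C@H](O[Si](C)(C)C(C)(C)C)Cc1c(OCOC)cc(OCOC)cc1OCOC | intermediate
18 | N-methoxy-N-methylbenzamide | CON(C)C(=O)c1ccccc1 | starting material
19 | {3-[(2R)-2-(tert-butyldimethylsilyloxy)-7-methyl-3-methylideneoct-6-en-1-yl]-2,4,6-tris(methoxymethoxy)phenyl}lithium | C=C(CCC=C(C)C)[C@H](O[Si](C)(C)C(C)(C)C)Cc1c(OCOC)cc(OCOC)c([Li])c1OCOC | intermediate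
20 | {3-[(2R)-2-(tert-butyldimethylsilyloxy)-7-methyl-3-methylideneoct-6-en-1-yl]-2,4,6-tris(methoxymethoxy)phenyl}(phenyl)methanone | C=C(CCC=C(C)C)[C@H](O[Si](C)(C)C(C)(C)C)Cc1c(OCOC)cc(OCOC)c(C(=O)c2ccccc2)c1OCOC | intermediate
21 | [2,4,6-trihydroxy-3-[(2R)-2-hydroxy-7-methyl-3-methylideneoct-6-en-1-yl]phenyl](phenyl)methanone | C=C(CCC=C(C)C)[C@H](O)Cc1c(O)cc(O)c(C(=O)c2ccccc2)c1O | target

**Count and risks**

Total step count: 11. Longest linear sequence: 8 steps (1, 2, 3, 7, 8, 9, 10, 11).

Steps most likely to fail:

1. Step 7. Oxidative addition of the electron-rich, doubly ortho-substituted triflate may be slow. Direct transfer of an alkenyl group from boron to palladium, protodeboronation of the ate complex, or a poorly face-selective metallate shift could then take over. The fallback sets out from 2 and 9 and comes back at 16.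
   - Lithiation of 2 as in step 2 and trapping of 3 with allyl bromide (CuBr·SMe2 cat., THF) would give 2-allyl-1,3,5-tris(methoxymethoxy)benzene F1.
   - Lemieux–Johnson cleavage (OsO4 cat., NaIO4, 2,6-lutidine, dioxane–water) would give 2-[2,4,6-tris(methoxymethoxy)phenyl]acetaldehyde F2.
   - Nozaki–Hiyama–Kishi coupling of F2 with enol triflate 9 (CrCl2, NiCl2 cat., DMF, rt) would give racemic 7-methyl-3-methylidene-1-[2,4,6-tris(methoxymethoxy)phenyl]oct-6-en-2-ol F3.
   - Dess–Martin oxidation (NaHCO3, CH2Cl2) would give 7-methyl-3-methylidene-1-[2,4,6-tris(methoxymethoxy)phenyl]oct-6-en-2-one F4.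
   - Corey–Bakshi–Shibata reduction ((S)-Me-oxazaborolidine, catecholborane, toluene, −78 °C, the 1-substituted vinyl group acting as the large substituent) should return the (R)-alcohol 16.

2. Step 10. Acyl transfer to the doubly ortho-substituted aryllithium may be slow. Base-induced fragmentation of the N-methoxy group of the amide, proton return to the ring, or deprotonation at benzylic C1' with loss of silanolate could then compete. The fallback sets out from 17 and comes back at 20.
   - Lithiation as in step 10 and trapping of 19 with the more electrophilic benzaldehyde (THF, −78 °C) would give {3-[(2R)-2-(tert-butyldimethylsilyloxy)-7-methyl-3-methylideneoct-6-en-1-yl]-2,4,6-tris(methoxymethoxy)phenyl}(phenyl)methanol F5 as a mixture of epimers at the new carbinol.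
   - Dess–Martin oxidation (or MnO2, CH2Cl2) would convert it to ketone 20.

3. Step 11. A freed ortho-hydroxyl may add to the protonated 1,1-disubstituted alkene (chroman formation), or the allylic alcohol may ionise, before the slowest acetal has been cleaved. The fallback sets out from 20 and comes back at 21; it replaces protic solvolysis by a two-stage, non-protic unmasking.
   - TMSOTf and 2,2'-bipyridyl (CH2Cl2, 0 °C → rt) would exchange the aryl acetals for silyl ethers, giving {3-[(2R)-2-(tert-butyldimethylsilyloxy)-7-methyl-3-methylideneoct-6-en-1-yl]-2,4,6-tris(trimethylsilyloxy)phenyl}(phenyl)methanone F6 in the flask.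
   - Aqueous work-up would hydrolyse it to {3-[(2R)-2-(tert-butyldimethylsilyloxy)-7-methyl-3-methylideneoct-6-en-1-yl]-2,4,6-trihydroxyphenyl}(phenyl)methanone F7.
   - Fluoride cleavage of the remaining silyl ether (TBAF buffered with AcOH, THF, 0 °C → rt) would give 21.

**Further compounds**

F1 | step 7 | 2-allyl-1,3,5-tris(methoxymethoxy)benzene | C=CCc1c(OCOC)cc(OCOC)cc1OCOC
F2 | step 7 | 2-[2,4,6-tris(methoxymethoxy)phenyl]acetaldehyde | O=CCc1c(OCOC)cc(OCOC)cc1OCOC
F3 | step 7 | racemic 7-methyl-3-methylidene-1-[2,4,6-tris(methoxymethoxy)phenyl]oct-6-en-2-ol | C=C(CCC=C(C)C)C(O)Cc1c(OCOC)cc(OCOC)cc1OCOC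
F4 | step 7 | 7-methyl-3-methylidene-1-[2,4,6-tris(methoxymethoxy)phenyl]oct-6-en-2-one | C=C(CCC=C(C)C)C(=O)Cc1c(OCOC)cc(OCOC)cc1OCOC
F5 | step 10 | {3-[(2R)-2-(tert-butyldimethylsilyloxy)-7-methyl-3-methylideneoct-6-en-1-yl]-2,4,6-tris(methoxymethoxy)phenyl}(phenyl)methanol | C=C(CCC=C(C)C)[C@H](O[Si](C)(C)C(C)(C)C)Cc1c(OCOC)cc(OCOC)c(C(O)c2ccccc2)c1OCOC
F6 | step 11 | {3-[(2R)-2-(tert-butyldimethylsilyloxy)-7-methyl-3-methylideneoct-6-en-1-yl]-2,4,6-tris(trimethylsilyloxy)phenyl}(phenyl)methanone | C=C(CCC=C(C)C)[C@H](O[Si](C)(C)C(C)(C)C)Cc1c(O[Si](C)(C)C)cc(O[Si](C)(C)C)c(C(=O)c2ccccc2)c1O[Si](C)(C)C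
F7 | step 11 | {3-[(2R)-2-(tert-butyldimethylsilyloxy)-7-methyl-3-methylideneoct-6-en-1-yl]-2,4,6-trihydroxyphenyl}(phenyl)methanone | C=C(CCC=C(C)C)[C@H](O[Si](C)(C)C(C)(C)C)Cc1c(O)cc(O)c(C(=O)c2ccccc2)c1O
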